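**Retrosynthetic overview**
- The strategy rests on the C5(Me)–C6 oxirane of the eleven-membered carbocycle (C1–C11), flanked by oxygenated C4 and C7. It is the oxidised form of an E-trisubstituted C5=C6 alkene, which maps back onto a ring alkyne C5≡C6.
- Oxirane ⇒ C7-hydroxyl-directed epoxidation; C5 methyl ⇒ C4-hydroxyl-directed trans-hydrostannation and methyl Stille coupling of the cycloalkyne.
- Cycloalkyne ⇒ ring-closing alkyne metathesis of a bis(propynyl) seco-diyne that already holds both Z-alkenes, the C8 ketone and the C4/C7 propargylic ethers.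
- Seco-diyne ⇒ Nozaki–Hiyama–Kishi coupling (C8–C9) of a (Z)-2-iodoallyl unit with (S)-2-silyloxypent-3-ynal from (R)-glyceraldehyde acetonide; C4 by CBS reduction of a Z-enynone; quaternary C1 from geraniol by Sharpless epoxidation and epoxy silyl ether rearrangement.
- Ring order: the eleven-membered carbocycle first (step 24), the oxirane last (step 30).

Key step: step 24

Remark: locants C1–C12 of the target are used for every intermediate (C12 is the CH2O carbon on C9); alcohol 26 is taken on as a mixture of C8 epimers, since C8 is oxidised in step 23.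

**Route**

Step 1
Reactants: 1 geraniol
Product: 2 (2R,3R)-2,3-epoxygeraniol
Conditions: Ti(OiPr)4 (5 mol %), D-(−)-diisopropyl tartrate (7 mol %), t-BuOOH, 4 Å MS, CH2Cl2, −20 °C
Reagents that add atoms: tert-butyl hydroperoxide CC(C)(C)OO
Why: Katsuki–Sharpless asymmetric epoxidation, in which the titanium tartrate binds the allylic alcohol so that only the 2,3-alkene reacts, and the D-(−)-tartrate should give the 2R,3R epoxide (mirror image of the L-(+)-tartrate outcome), the E geometry fixing the relative configuration.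

Step 2
Reactants: 2 (2R,3R)-2,3-epoxygeraniol
Product: 3 (2R,3R)-2,3-epoxygeranyl tert-butyldimethylsilyl ether
Conditions: TBSCl, imidazole, DMF, 0 °C to rt
Reagents that add atoms: tert-butyldimethylsilyl chloride C[Si](C)(Cl)C(C)(C)C
Why: Standard silylation of a primary alcohol, which installs the silyl ether needed for the rearrangement.

Step 3
Reactants: 3 (2R,3R)-2,3-epoxygeranyl tert-butyldimethylsilyl ether
Product: 4 (R)-2-[(tert-butyldimethylsilyloxy)methyl]-2,6-dimethylhept-5-enal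
Conditions: MABR [methylaluminium bis(4-bromo-2,6-di-tert-butylphenoxide), from Me3Al and the phenol, 20 mol %], CH2Cl2, −78 to −20 °C
Reagents that add atoms: none
Why: Organoaluminium-promoted epoxy silyl ether rearrangement (semipinacol type): the bulky Lewis acid opens the epoxide at tertiary C3 and the siloxymethyl group shifts from C2 to C3 anti to the leaving oxygen, so the epoxide configuration is transferred with inversion to the quaternary carbon (future C1) and old C2 becomes the aldehyde.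

Step 4
Reactants: 4 (R)-2-[(tert-butyldimethylsilyloxy)methyl]-2,6-dimethylhept-5-enal
Product: 5 (S)-tert-butyldimethyl[(2,6-dimethyl-2-vinylhept-5-enyl)oxy]silane
Conditions: Ph3PCH3Br, KOtBu, THF, 0 °C to rt
Reagents that add atoms: methyltriphenylphosphonium bromide C[P+](c1ccccc1)(c1ccccc1)c1ccccc1.[Br-]
Why: Wittig methylenation of an aldehyde that has no α-hydrogen, so the quaternary centre cannot epimerise.

Step 5
Reactants: 5 (S)-tert-butyldimethyl[(2,6-dimethyl-2-vinylhept-5-enyl)oxy]silane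
Product: 7 (S)-3-[(tert-butyldimethylsilyloxy)methyl]-3,7-dimethyloct-6-en-1-ol, via alkylborane 6 (not isolated)
Conditions: 9-BBN, THF, 0 °C to rt; then NaOH, H2O2, 0 °C
Reagents that add atoms: 9-borabicyclo[3.3.1]nonane [H]B1C2CCCC1CCC2 (atoms in 6 only); hydrogen peroxide OO
Why: Hydroboration–oxidation, in which 9-BBN selects the monosubstituted vinyl group over the trisubstituted alkene and places boron on the terminal carbon (future C10).

Step 6
Reactants: 7 (S)-3-[(tert-butyldimethylsilyloxy)methyl]-3,7-dimethyloct-6-en-1-ol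
Product: 8 (S)-3-[(tert-butyldimethylsilyloxy)methyl]-3,7-dimethyloct-6-enal
Conditions: Dess–Martin periodinane, NaHCO3, CH2Cl2, 0 °C to rt
Reagents that add atoms: none
Why: Dess–Martin oxidation under buffered, non-acidic conditions, which avoids ene/Prins cyclisation of this citronellal-type aldehyde.

Step 7
Reactants: 8 (S)-3-[(tert-butyldimethylsilyloxy)methyl]-3,7-dimethyloct-6-enal
Product: 9 ethyl (2Z,5S)-5-[(tert-butyldimethylsilyloxy)methyl]-2-iodo-5,9-dimethyldeca-2,8-dienoate
Conditions: Ph3P=CHCO2Et, NIS, CH2Cl2, −20 °C; then 8, rt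
Reagents that add atoms: ethyl (triphenylphosphoranylidene)acetate CCOC(=O)C=P(c1ccccc1)(c1ccccc1)c1ccccc1; N-iodosuccinimide O=C1CCC(=O)N1I
Why: Wittig reaction of the stabilised α-iodo ylide formed in situ, which puts the ester trans to the alkyl chain and therefore iodine cis to C11 (2Z), the geometry the C9=C10 alkene needs.

Step 8
Reactants: 9 ethyl (2Z,5S)-5-[(tert-butyldimethylsilyloxy)methyl]-2-iodo-5,9-dimethyldeca-2,8-dienoate
Product: 10 (2Z,5S)-5-[(tert-butyldimethylsilyloxy)methyl]-2-iodo-5,9-dimethyldeca-2,8-dien-1-ol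
Conditions: DIBAL-H, CH2Cl2, −78 °C; Rochelle salt
Reagents that add atoms: none
Why: 1,2-Reduction of the enoate with DIBAL-H at low temperature leaves the vinyl iodide and the alkene geometry untouched.

Step 9
Reactants: 10 (2Z,5S)-5-[(tert-butyldimethylsilyloxy)methyl]-2-iodo-5,9-dimethyldeca-2,8-dien-1-ol
Product: 11 (2Z,5S)-1-(tert-butyldiphenylsilyloxy)-5-[(tert-butyldimethylsilyloxy)methyl]-2-iodo-5,9-dimethyldeca-2,8-diene
Conditions: TBDPSCl, imidazole, DMF, rt
Reagents that add atoms: tert-butyldiphenylsilyl chloride CC(C)(C)[Si](Cl)(c1ccccc1)c1ccccc1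
Why: Silylation of the primary allylic alcohol (C12–O) with a group that survives the later acid steps.

Step 10
Reactants: 11 (2Z,5S)-1-(tert-butyldiphenylsilyloxy)-5-[(tert-butyldimethylsilyloxy)methyl]-2-iodo-5,9-dimethyldeca-2,8-diene
Product: 12 (2S,4Z)-6-(tert-butyldiphenylsilyloxy)-5-iodo-2-methyl-2-(4-methylpent-3-enyl)hex-4-en-1-ol
Conditions: CSA (10 mol %), MeOH/CH2Cl2, 0 °C to rt
Reagents that add atoms: none
Why: Acid-catalysed methanolysis cleaves the TBS ether much faster than the more acid-stable TBDPS ether, so the neopentyl alcohol is freed selectively.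

Step 11
Reactants: 12 (2S,4Z)-6-(tert-butyldiphenylsilyloxy)-5-iodo-2-methyl-2-(4-methylpent-3-enyl)hex-4-en-1-ol
Product: 13 (2S,4Z)-6-(tert-butyldiphenylsilyloxy)-5-iodo-2-methyl-2-(4-methylpent-3-enyl)hex-4-enal
Conditions: Dess–Martin periodinane, NaHCO3, CH2Cl2, 0 °C to rt
Reagents that add atoms: none
Why: Dess–Martin oxidation to an aldehyde whose α-carbon is quaternary, so no epimerisation is possible.

Step 12
Reactants: 13 (2S,4Z)-6-(tert-butyldiphenylsilyloxy)-5-iodo-2-methyl-2-(4-methylpent-3-enyl)hex-4-enal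
Product: 14 (2Z,4S,6Z)-8-(tert-butyldiphenylsilyloxy)-7-iodo-N-methoxy-N,4-dimethyl-4-(4-methylpent-3-enyl)octa-2,6-dienamide
Conditions: (CF3CH2O)2P(O)CH2C(O)N(OMe)Me, KHMDS, 18-crown-6, THF, −78 °C
Reagents that add atoms: N-methoxy-N-methyl-2-[bis(2,2,2-trifluoroethoxy)phosphoryl]acetamide CON(C)C(=O)CP(=O)(OCC(F)(F)F)OCC(F)(F)F
Why: Still–Gennari-type Horner–Wadsworth–Emmons olefination, in which the electron-poor phosphonate and the crown-ether-separated potassium ion make elimination from the kinetic adduct fast and should give the Z (C2=C3) Weinreb amide.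

Step 13
Reactants: 14 (2Z,4S,6Z)-8-(tert-butyldiphenylsilyloxy)-7-iodo-N-methoxy-N,4-dimethyl-4-(4-methylpent-3-enyl)octa-2,6-dienamide
Product: 15 (5Z,7S,9Z)-11-(tert-butyldiphenylsilyloxy)-10-iodo-7-methyl-7-(4-methylpent-3-enyl)undeca-5,9-dien-2-yn-4-one
Conditions: 1-propynylmagnesium bromide, THF, −20 to 0 °C; cold aq. NH4Cl
Reagents that add atoms: 1-propynylmagnesium bromide CC#C[Mg]Br
Why: Weinreb ketone synthesis, in which the chelated tetrahedral adduct prevents over-addition and the alkynyl Grignard reagent does not exchange with the vinyl iodide.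

Step 14
Reactants: 15 (5Z,7S,9Z)-11-(tert-butyldiphenylsilyloxy)-10-iodo-7-methyl-7-(4-methylpent-3-enyl)undeca-5,9-dien-2-yn-4-one
Product: 16 (4R,5Z,7S,9Z)-11-(tert-butyldiphenylsilyloxy)-10-iodo-7-methyl-7-(4-methylpent-3-enyl)undeca-5,9-dien-2-yn-4-ol
Conditions: (R)-Me-CBS (20 mol %), catecholborane, toluene, −78 °C
Reagents that add atoms: none
Why: Corey–Bakshi–Shibata reduction, in which the slim propynyl group should act as the small and the branched Z-alkenyl group as the large substituent, so the (R)-oxazaborolidine should deliver hydride to the Si face and set C4 as R, with catecholborane giving 1,2-reduction only.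

Step 15
Reactants: 16 (4R,5Z,7S,9Z)-11-(tert-butyldiphenylsilyloxy)-10-iodo-7-methyl-7-(4-methylpent-3-enyl)undeca-5,9-dien-2-yn-4-ol
Product: 17 triethylsilyl ether of 16 [(4R,5Z,7S,9Z)-4-(triethylsilyloxy) compound]
Conditions: TESCl, imidazole, CH2Cl2, 0 °C
Reagents that add atoms: triethylsilyl chloride CC[Si](Cl)(CC)CC
Why: Silylation of the secondary alcohol with the most labile of the three silyl groups, so that O4 can be freed alone after ring closure.

Step 16
Reactants: 18 (R)-glyceraldehyde acetonide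
Product: 19 (S)-4-(2,2-dibromovinyl)-2,2-dimethyl-1,3-dioxolane
Conditions: CBr4, PPh3, Et3N (buffer), CH2Cl2, 0 °C
Reagents that add atoms: carbon tetrabromide BrC(Br)(Br)Br
Why: Corey–Fuchs (Ramirez) dibromo-olefination of the aldehyde, which does not touch the adjacent stereocentre.

Step 17
Reactants: 19 (S)-4-(2,2-dibromovinyl)-2,2-dimethyl-1,3-dioxolane
Product: 21 (S)-2,2-dimethyl-4-(prop-1-ynyl)-1,3-dioxolane, via lithium acetylide 20 (not isolated)
Conditions: n-BuLi (2.1 equiv), THF, −78 °C; then MeI, −78 °C to rt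
Reagents that add atoms: n-butyllithium [Li]CCCC (atoms in 20 only); iodomethane CI
Why: Second stage of the Corey–Fuchs sequence (bromine–lithium exchange, 1,2-shift to the alkyne, deprotonation) followed by C-methylation of the acetylide, which gives the methyl-capped alkyne needed for metathesis.

Step 18
Reactants: 21 (S)-2,2-dimethyl-4-(prop-1-ynyl)-1,3-dioxolane
Product: 22 (S)-pent-3-yne-1,2-diol
Conditions: Dowex 50W-X8 (H+), MeOH, rt
Reagents that add atoms: none
Why: Acid-catalysed transacetalisation removes the acetonide without affecting the stereocentre.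

Step 19
Reactants: 22 (S)-pent-3-yne-1,2-diol
Product: 23 (S)-1,2-bis(tert-butyldimethylsilyloxy)pent-3-yne
Conditions: TBSCl (2.5 equiv), imidazole, DMF, rt
Reagents that add atoms: tert-butyldimethylsilyl chloride C[Si](C)(Cl)C(C)(C)C
Why: Exhaustive silylation of both hydroxyl groups.

Step 20
Reactants: 23 (S)-1,2-bis(tert-butyldimethylsilyloxy)pent-3-yne
Product: 24 (S)-2-(tert-butyldimethylsilyloxy)pent-3-yn-1-ol
Conditions: HF·pyridine, pyridine, THF, 0 °C
Reagents that add atoms: none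
Why: Desilylation is faster at the unhindered primary silyl ether than at the secondary propargylic one.

Step 21
Reactants: 24 (S)-2-(tert-butyldimethylsilyloxy)pent-3-yn-1-ol
Product: 25 (S)-2-(tert-butyldimethylsilyloxy)pent-3-ynal
Conditions: Dess–Martin periodinane, NaHCO3, CH2Cl2, 0 °C; used at once
Reagents that add atoms: none
Why: Dess–Martin oxidation under amine-free conditions should give the α-silyloxy propargylic aldehyde without enolisation of the future C7 centre.

Step 22
Reactants: 17 triethylsilyl ether of 16, 25 (S)-2-(tert-butyldimethylsilyloxy)pent-3-ynal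
Product: 26 (4R,7S,8RS)-seco-diynol MeC≡C–CH(OTES)–CH=CH–C(Me)(homoprenyl)–CH2–CH=C(CH2OTBDPS)–CH(OH)–CH(OTBS)–C≡CMe (2Z, 9Z, 1S)
Conditions: CrCl2 (8 equiv), NiCl2 (2 mol %), DMSO/THF, rt
Reagents that add atoms: none
Why: Nozaki–Hiyama–Kishi reaction, in which nickel inserts into the C9–I bond with retention, the alkenylchromium(III) species adds to the aldehyde under non-basic conditions, and so the C9=C10 geometry and the C7 centre are kept while the C8 configuration is irrelevant.

Step 23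
Reactants: 26 (4R,7S,8RS)-seco-diynol
Product: 27 (1S,4R,7S)-seco-diyne ketone MeC≡C–CH(OTES)–CH=CH–C(Me)(homoprenyl)–CH2–CH=C(CH2OTBDPS)–C(=O)–CH(OTBS)–C≡CMe (2Z, 9Z)
Conditions: Dess–Martin periodinane, NaHCO3, CH2Cl2, 0 °C
Reagents that add atoms: none
Why: Dess–Martin oxidation of the allylic alcohol to the enone under neutral conditions, which should leave the acidic C7–H and the enone geometry untouched.

Step 24
Reactants: 27 (1S,4R,7S)-seco-diyne ketone
Product: 28 (1S,2Z,4R,7S,9Z)-7-(tert-butyldimethylsilyloxy)-9-[(tert-butyldiphenylsilyloxy)methyl]-1-methyl-1-(4-methylpent-3-enyl)-4-(triethylsilyloxy)cycloundeca-2,9-dien-5-yn-8-one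
Conditions: [Mo(≡CC6H4-4-OMe)(OSiPh3)3] (20 mol %), 5 Å MS, toluene (1 mM), 60–80 °C
Reagents that add atoms: none
Why: Ring-closing alkyne metathesis: the molybdenum alkylidyne adds to each methyl-capped alkyne by [2+2] cycloaddition and cycloreverts through molybdacyclobutadienes, releasing but-2-yne and joining C5 to C6. The closest known reaction type is the molybdenum silanolate-catalysed RCAM of bis(propynyl) substrates to macrocyclic cycloalkynes, for which eleven-membered rings are at the small end. The one ring formed is the eleven-membered carbocycle, closed end to end between the two alkyne termini of a single chain; no stereocentre is created and C4 and C7 are spectators. The step needs cyclisation to win over intermolecular oligomerisation, which high dilution, trapping of but-2-yne by the sieves and the turn elements of the chain (two cis alkenes, the gem-disubstituted C1 and sp2 C8) should favour, with oligomers able to re-enter the metathesis equilibrium. It also needs chemoselectivity for the alkynes over four alkenes, the ketone and three silyl ethers, which alkylidynes of this type show.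

Step 25
Reactants: 28 cycloalkyne (4-OTES)
Product: 29 (1S,2Z,4R,7S,9Z)-7-(tert-butyldimethylsilyloxy)-9-[(tert-butyldiphenylsilyloxy)methyl]-4-hydroxy-1-methyl-1-(4-methylpent-3-enyl)cycloundeca-2,9-dien-5-yn-8-one
Conditions: PPTS, MeOH/CH2Cl2, 0 °C
Reagents that add atoms: none
Why: Mild acid methanolysis removes the triethylsilyl ether far faster than the secondary TBS and primary TBDPS ethers and uses no base, so C7 is not at risk.

Step 26
Reactants: 29 cycloalkyne (4-OH)
Product: 30 (1S,2Z,4R,5Z,7S,9Z)-7-(tert-butyldimethylsilyloxy)-9-[(tert-butyldiphenylsilyloxy)methyl]-4-hydroxy-1-methyl-1-(4-methylpent-3-enyl)-5-(tributylstannyl)cycloundeca-2,5,9-trien-8-one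
Conditions: [Cp*RuCl]4 (5 mol %), Bu3SnH, CH2Cl2, rt
Reagents that add atoms: tributyltin hydride CCCC[SnH](CCCC)CCCC
Why: Ruthenium-catalysed trans-hydrostannation, in which a hydrogen bond from the free C4 hydroxyl to the chloride ligand places tin on the proximal C5 and hydrogen anti on C6, giving the ring alkene with C4 and C7 trans.

Step 27
Reactants: 30 alkenylstannane
Product: 31 (1S,2Z,4R,5E,7S,9Z)-7-(tert-butyldimethylsilyloxy)-9-[(tert-butyldiphenylsilyloxy)methyl]-4-hydroxy-1,5-dimethyl-1-(4-methylpent-3-enyl)cycloundeca-2,5,9-trien-8-one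
Conditions: MeI, CuTC, [Ph2PO2][NBu4], Pd(PPh3)4 (10 mol %), DMF, rt
Reagents that add atoms: iodomethane CI
Why: Copper-assisted Stille-type methylation of the alkenylstannane (tin-to-copper exchange, phosphinate as tin scavenger), which tolerates the free hydroxyl and proceeds with retention to give the E-trisubstituted alkene.

Step 28
Reactants: 31 C4 alcohol, 32 3-methylbut-2-enoic acid
Product: 34 (1S,2Z,4R,5E,7S,9Z)-7-(tert-butyldimethylsilyloxy)-9-[(tert-butyldiphenylsilyloxy)methyl]-1,5-dimethyl-1-(4-methylpent-3-enyl)-8-oxocycloundeca-2,5,9-trien-4-yl 3-methylbut-2-enoate, via mixed anhydride 33 (not isolated)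
Conditions: 32, 2,4,6-Cl3C6H2COCl, Et3N, toluene, rt; then 31, DMAP, rt
Reagents that add atoms: 2,4,6-trichlorobenzoyl chloride O=C(Cl)c1c(Cl)cc(Cl)cc1Cl (atoms in 33 only)
Why: Yamaguchi esterification through the mixed anhydride acylates the hindered secondary allylic alcohol and avoids the acid chloride/ketene pathway that deconjugates senecioates.

Step 29
Reactants: 34 bis-silyl senecioate
Product: 35 (1S,2Z,4R,5E,7S,9Z)-7-hydroxy-9-(hydroxymethyl)-1,5-dimethyl-1-(4-methylpent-3-enyl)-8-oxocycloundeca-2,5,9-trien-4-yl 3-methylbut-2-enoate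
Conditions: TBAF, AcOH (1:1), THF, 0 °C to rt
Reagents that add atoms: none
Why: Buffered fluoride cleaves both silyl ethers while the acetic acid suppresses base-mediated epimerisation at C7 and ester cleavage.

Step 30
Reactants: 35 diol
Product: 36 CNP0163063.1 [(1S,2Z,4R,5S,6S,7S,9Z)-5,6-epoxide]
Conditions: VO(acac)2 (10 mol %), t-BuOOH, CH2Cl2, 0 °C
Reagents that add atoms: tert-butyl hydroperoxide CC(C)(C)OO
Why: Hydroxyl-directed vanadium epoxidation, in which the C7 vanadate delivers oxygen only to the adjacent C5=C6 alkene and to the face on which the C7–O bond lies when C7–H eclipses the alkene to avoid A(1,3) strain with the C5 methyl (the exposed ring face, giving 5S,6S), while the E geometry fixes C4 and C7 trans on the oxirane.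

**Compound list**
1 | geraniol | CC(C)=CCC/C(C)=C/CO | starting material
2 | (2R,3R)-2,3-epoxygeraniol | CC(C)=CCC[C@@]1(C)O[C@@H]1CO | intermediate
3 | (2R,3R)-2,3-epoxygeranyl tert-butyldimethylsilyl ether | CC(C)=CCC[C@@]1(C)O[C@@H]1CO[Si](C)(C)C(C)(C)C | intermediate
4 | (R)-2-[(tert-butyldimethylsilyloxy)methyl]-2,6-dimethylhept-5-enal | CC(C)=CCC[C@](C=O)(C)CO[Si](C)(C)C(C)(C)C | intermediate
5 | (S)-tert-butyldimethyl[(2,6-dimethyl-2-vinylhept-5-enyl)oxy]silane | CC(C)=CCC[C@](C=C)(C)CO[Si](C)(C)C(C)(C)C | intermediate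
6 | alkylborane (B-alkyl-9-BBN adduct of 5, boron on the terminal carbon) | CC(C)=CCC[C@](CCB1C2CCCC1CCC2)(C)CO[Si](C)(C)C(C)(C)C | intermediate (not isolated)
7 | (S)-3-[(tert-butyldimethylsilyloxy)methyl]-3,7-dimethyloct-6-en-1-ol | CC(C)=CCC[C@](CCO)(C)CO[Si](C)(C)C(C)(C)C | intermediate
8 | (S)-3-[(tert-butyldimethylsilyloxy)methyl]-3,7-dimethyloct-6-enal | CC(C)=CCC[C@](CC=O)(C)CO[Si](C)(C)C(C)(C)C | intermediate
9 | ethyl (2Z,5S)-5-[(tert-butyldimethylsilyloxy)methyl]-2-iodo-5,9-dimethyldeca-2,8-dienoate | CC(C)=CCC[C@](C/C=C(\I)C(=O)OCC)(C)CO[Si](C)(C)C(C)(C)C | intermediate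
10 | (2Z,5S)-5-[(tert-butyldimethylsilyloxy)methyl]-2-iodo-5,9-dimethyldeca-2,8-dien-1-ol | CC(C)=CCC[C@](C/C=C(\I)CO)(C)CO[Si](C)(C)C(C)(C)C | intermediate
11 | (2Z,5S)-1-(tert-butyldiphenylsilyloxy)-5-[(tert-butyldimethylsilyloxy)methyl]-2-iodo-5,9-dimethyldeca-2,8-diene | CC(C)=CCC[C@](C/C=C(\I)CO[Si](c1ccccc1)(c1ccccc1)C(C)(C)C)(C)CO[Si](C)(C)C(C)(C)C | intermediate
12 | (2S,4Z)-6-(tert-butyldiphenylsilyloxy)-5-iodo-2-methyl-2-(4-methylpent-3-enyl)hex-4-en-1-ol | CC(C)=CCC[C@](C/C=C(\I)CO[Si](c1ccccc1)(c1ccccc1)C(C)(C)C)(C)CO | intermediate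
13 | (2S,4Z)-6-(tert-butyldiphenylsilyloxy)-5-iodo-2-methyl-2-(4-methylpent-3-enyl)hex-4-enal | CC(C)=CCC[C@](C/C=C(\I)CO[Si](c1ccccc1)(c1ccccc1)C(C)(C)C)(C)C=O | intermediate
14 | (2Z,4S,6Z)-8-(tert-butyldiphenylsilyloxy)-7-iodo-N-methoxy-N,4-dimethyl-4-(4-methylpent-3-enyl)octa-2,6-dienamide | CC(C)=CCC[C@](C/C=C(\I)CO[Si](c1ccccc1)(c1ccccc1)C(C)(C)C)(C)/C=C\C(=O)N(C)OC | intermediate
15 | (5Z,7S,9Z)-11-(tert-butyldiphenylsilyloxy)-10-iodo-7-methyl-7-(4-methylpent-3-enyl)undeca-5,9-dien-2-yn-4-one | CC(C)=CCC[C@](C/C=C(\I)CO[Si](c1ccccc1)(c1ccccc1)C(C)(C)C)(C)/C=C\C(=O)C#CC | intermediate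
16 | (4R,5Z,7S,9Z)-11-(tert-butyldiphenylsilyloxy)-10-iodo-7-methyl-7-(4-methylpent-3-enyl)undeca-5,9-dien-2-yn-4-ol | CC(C)=CCC[C@](C/C=C(\I)CO[Si](c1ccccc1)(c1ccccc1)C(C)(C)C)(C)/C=C\[C@@H](O)C#CC | intermediate
17 | triethylsilyl ether of 16 | CC(C)=CCC[C@](C/C=C(\I)CO[Si](c1ccccc1)(c1ccccc1)C(C)(C)C)(C)/C=C\[C@@H](O[Si](CC)(CC)CC)C#CC | intermediate
18 | (R)-glyceraldehyde acetonide | O=C[C@H]1COC(C)(C)O1 | starting material
19 | (S)-4-(2,2-dibromovinyl)-2,2-dimethyl-1,3-dioxolane | BrC(Br)=C[C@H]1COC(C)(C)O1 | intermediate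
20 | lithium acetylide of (S)-4-ethynyl-2,2-dimethyl-1,3-dioxolane | [Li]C#C[C@H]1COC(C)(C)O1 | intermediate (not isolated)
21 | (S)-2,2-dimethyl-4-(prop-1-ynyl)-1,3-dioxolane | CC#C[C@H]1COC(C)(C)O1 | intermediate
22 | (S)-pent-3-yne-1,2-diol | CC#C[C@H](O)CO | intermediate
23 | (S)-1,2-bis(tert-butyldimethylsilyloxy)pent-3-yne | CC#C[C@H](O[Si](C)(C)C(C)(C)C)CO[Si](C)(C)C(C)(C)C | intermediate
24 | (S)-2-(tert-butyldimethylsilyloxy)pent-3-yn-1-ol | CC#C[C@H](O[Si](C)(C)C(C)(C)C)CO | intermediate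
25 | (S)-2-(tert-butyldimethylsilyloxy)pent-3-ynal | CC#C[C@H](O[Si](C)(C)C(C)(C)C)C=O | intermediate
26 | (1S,4R,7S,8RS)-seco-diynol (C8 carbinol, 2Z, 9Z) | CC(C)=CCC[C@](C/C=C(/CO[Si](c1ccccc1)(c1ccccc1)C(C)(C)C)C(O)[C@@H](O[Si](C)(C)C(C)(C)C)C#CC)(C)/C=C\[C@@H](O[Si](CC)(CC)CC)C#CC | intermediate
27 | (1S,4R,7S)-seco-diyne ketone (2Z, 9Z; 4-OTES, 7-OTBS, 12-OTBDPS) | CC(C)=CCC[C@](C/C=C(/CO[Si](c1ccccc1)(c1ccccc1)C(C)(C)C)C(=O)[C@@H](O[Si](C)(C)C(C)(C)C)C#CC)(C)/C=C\[C@@H](O[Si](CC)(CC)CC)C#CC | intermediate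
28 | (1S,2Z,4R,7S,9Z)-7-(tert-butyldimethylsilyloxy)-9-[(tert-butyldiphenylsilyloxy)methyl]-1-methyl-1-(4-methylpent-3-enyl)-4-(triethylsilyloxy)cycloundeca-2,9-dien-5-yn-8-one | CC(C)=CCC[C@]1(C)/C=C\[C@@H](O[Si](CC)(CC)CC)C#C[C@H](O[Si](C)(C)C(C)(C)C)C(=O)/C(CO[Si](c2ccccc2)(c2ccccc2)C(C)(C)C)=C\C1 | intermediate
29 | 4-hydroxy cycloalkyne (28 without the triethylsilyl group) | CC(C)=CCC[C@]1(C)/C=C\[C@@H](O)C#C[C@H](O[Si](C)(C)C(C)(C)C)C(=O)/C(CO[Si](c2ccccc2)(c2ccccc2)C(C)(C)C)=C\C1 | intermediate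
30 | (5Z)-5-tributylstannyl trienone (tin on C5, C4 and C7 trans) | CC(C)=CCC[C@]1(C)/C=C\[C@@H](O)/C([Sn](CCCC)(CCCC)CCCC)=C/[C@H](O[Si](C)(C)C(C)(C)C)C(=O)/C(CO[Si](c2ccccc2)(c2ccccc2)C(C)(C)C)=C\C1 | intermediate
31 | (5E)-5-methyl trienone with free 4-OH | CC(C)=CCC[C@]1(C)/C=C\[C@@H](O)/C(C)=C/[C@H](O[Si](C)(C)C(C)(C)C)C(=O)/C(CO[Si](c2ccccc2)(c2ccccc2)C(C)(C)C)=C\C1 | intermediate
32 | 3-methylbut-2-enoic acid (senecioic acid) | CC(C)=CC(=O)O | starting material
33 | 3-methylbut-2-enoic 2,4,6-trichlorobenzoic anhydride | CC(C)=CC(=O)OC(=O)c1c(Cl)cc(Cl)cc1Cl | intermediate (not isolated)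
34 | 4-O-senecioate with 7-OTBS and 12-OTBDPS | CC(C)=CCC[C@]1(C)/C=C\[C@@H](OC(=O)C=C(C)C)/C(C)=C/[C@H](O[Si](C)(C)C(C)(C)C)C(=O)/C(CO[Si](c2ccccc2)(c2ccccc2)C(C)(C)C)=C\C1 | intermediate
35 | (1S,2Z,4R,5E,7S,9Z)-7-hydroxy-9-(hydroxymethyl)-1,5-dimethyl-1-(4-methylpent-3-enyl)-8-oxocycloundeca-2,5,9-trien-4-yl 3-methylbut-2-enoate | CC(C)=CCC[C@]1(C)/C=C\[C@@H](OC(=O)C=C(C)C)/C(C)=C/[C@H](O)C(=O)/C(CO)=C\C1 | intermediate
36 | CNP0163063.1 | CC(C)=CCC[C@]1(C)/C=C\[C@@H](OC(=O)C=C(C)C)[C@]2(C)O[C@H]2[C@H](O)C(=O)/C(CO)=C\C1 | target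

**Step count and risks**

Total step count: 30. Longest linear sequence: 24 (steps 1–15 and 22–30); the aldehyde 25 takes six steps (16–21).

Steps most likely to fail:

1. Step 24. The strained eleven-membered cycloalkyne may lose to intermolecular metathesis, so that the diyne is consumed by oligomerisation, or the catalyst may be held by the propargylic ethers and the ketone. The fallback exchanges the roles of the two couplings and closes the ring by an irreversible C8–C9 bond formation. It sets out from 17 and 24. Alcohol 24 is acetylated (Ac2O, pyridine) to (S)-2-(tert-butyldimethylsilyloxy)pent-3-ynyl acetate F1. Intermolecular alkyne cross-metathesis of 17 with an excess of F1 (same molybdenum alkylidyne, 5 Å MS, toluene) should give the acyclic C5≡C6 product F2. Methanolysis (K2CO3, MeOH, 0 °C) gives the primary alcohol F3, and Dess–Martin oxidation gives the aldehyde F4. An intramolecular Nozaki–Hiyama–Kishi reaction at high dilution (CrCl2, NiCl2, DMSO/THF) closes the ring to the cyclic C8 carbinol F5, and Dess–Martin oxidation brings the sequence back to the route at 28.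

2. Step 30. Oxygen transfer may be misdirected: vanadium may be bound by the C12 hydroxyl or the C7/C8 ketol instead of acting through C7–O alone, which would lead to attack on other alkenes, ketol oxidation or loss of facial control. The fallback changes the order so that only one hydroxyl is present during epoxidation. It sets out from 34. Brief treatment with HF·pyridine (pyridine, THF, 0 °C) removes only the α-keto secondary TBS group and gives the C7 alcohol with C12 still silylated F6. Vanadium-directed epoxidation (VO(acac)2, t-BuOOH) then has a single binding site and gives the 12-O-TBDPS ether of the target F7. Buffered fluoride (TBAF, AcOH) removes the TBDPS group and returns to the route at 36.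

3. Step 14. Facial discrimination in the reduction may be poor because both ketone substituents are unsaturated, and the Z-enynone may isomerise before it is reduced. The fallback sets C4 by asymmetric C–C bond formation and avoids the enynone. It sets out from 14. DIBAL-H (THF, −78 °C) reduces the Weinreb amide to the Z-enal F8. Zinc–ProPhenol-catalysed addition of propyne (Me2Zn, the ProPhenol antipode that sends the alkynylzinc to the Si face of the aldehyde) gives the 4R propargylic alcohol and returns to the route at 16.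

Further compounds
F1 | step 24 | (S)-2-(tert-butyldimethylsilyloxy)pent-3-ynyl acetate | CC#C[C@H](O[Si](C)(C)C(C)(C)C)COC(C)=O
F2 | step 24 | acyclic cross-metathesis product (C5≡C6 joined, C8 acetate, C9 iodide) | CC(C)=CCC[C@](C/C=C(\I)CO[Si](c1ccccc1)(c1ccccc1)C(C)(C)C)(C)/C=C\[C@@H](O[Si](CC)(CC)CC)C#C[C@H](O[Si](C)(C)C(C)(C)C)COC(C)=O
F3 | step 24 | C8 primary alcohol from F2 | CC(C)=CCC[C@](C/C=C(\I)CO[Si](c1ccccc1)(c1ccccc1)C(C)(C)C)(C)/C=C\[C@@H](O[Si](CC)(CC)CC)C#C[C@H](O[Si](C)(C)C(C)(C)C)CO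
F4 | step 24 | C8 aldehyde from F3 | CC(C)=CCC[C@](C/C=C(\I)CO[Si](c1ccccc1)(c1ccccc1)C(C)(C)C)(C)/C=C\[C@@H](O[Si](CC)(CC)CC)C#C[C@H](O[Si](C)(C)C(C)(C)C)C=O
F5 | step 24 | cyclic C8 carbinol (8-hydroxy analogue of 28) | CC(C)=CCC[C@]1(C)/C=C\[C@@H](O[Si](CC)(CC)CC)C#C[C@H](O[Si](C)(C)C(C)(C)C)C(O)/C(CO[Si](c2ccccc2)(c2ccccc2)C(C)(C)C)=C\C1
F6 | step 30 | C7 alcohol of 34 with C12 still TBDPS-protected | CC(C)=CCC[C@]1(C)/C=C\[C@@H](OC(=O)C=C(C)C)/C(C)=C/[C@H](O)C(=O)/C(CO[Si](c2ccccc2)(c2ccccc2)C(C)(C)C)=C\C1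
F7 | step 30 | 12-O-TBDPS ether of the target | CC(C)=CCC[C@]1(C)/C=C\[C@@H](OC(=O)C=C(C)C)[C@]2(C)O[C@H]2[C@H](O)C(=O)/C(CO[Si](c3ccccc3)(c3ccccc3)C(C)(C)C)=C\C1
F8 | step 14 | (2Z,4S,6Z)-8-(tert-butyldiphenylsilyloxy)-7-iodo-4-methyl-4-(4-methylpent-3-enyl)octa-2,6-dienal | CC(C)=CCC[C@](C/C=C(\I)CO[Si](c1ccccc1)(c1ccccc1)C(C)(C)C)(C)/C=C\C=O
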